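**Retrosynthetic overview**
- The route rests on one feature of the bicyclo[3.3.1]nonane core: the quaternary bridgehead C5 is bonded to the oxygen-bearing sp2 carbon C4 of ring B (C1-C2-C3-C4-C5-C9). This C4-C5 bond is made last, so ring C (C1-C8-C7-C6-C5-C9) is built first and ring B second.
- Ring B: gold-triggered 6-endo-dig attack of the C5=C9 enol silane on a bromoynone held on C1 (C2 carbonyl, C3≡C4-Br). Bromide-to-methoxide exchange, C3 aroylation, desilylation and O-demethylation finish the synthesis.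
- Quaternary C1: isobutenyl cuprate addition to a C1-methylene ketone, then aldol of the resulting enolate with 3-(trimethylsilyl)propynal trans to the C7 prenyl. The C5 chain comes from enolate alkylation with a (4S)-4-silyloxygeranyl bromide made by asymmetric allylboration and cross-metathesis.
- Ring C: enantioselective Diels-Alder reaction of the silyloxydiene from mesityl oxide with 2,2,2-trifluoroethyl acrylate sets C7 and leaves an enol silane toward C1; the ester is converted to prenyl and C1 is methylenated by a Mannich sequence.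

Key step: step 18

Remarks on the chemistry:
- Locants C1-C9 are those of the bicyclic target and are used for the ring C intermediates as well. Descriptors of the target refer to the enol tautomer drawn.
- The sense of induction in steps 2 and 9 is assumed from the accepted models for these reagents. If either proves opposite, the antipodal ligand or borane is used.

**Route**

Step 1
Reactants: 1 mesityl oxide
Product: 2 triisopropyl[(4-methylpenta-1,3-dien-2-yl)oxy]silane
Conditions: LDA, THF, −78 °C; then TIPSOTf, −78 → 0 °C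
Reagents that add atoms: triisopropylsilyl triflate, CC(C)[Si](C(C)C)(C(C)C)OS(=O)(=O)C(F)(F)F
Why: Kinetic deprotonation of the enone at the acetyl methyl and O-silylation (silyl enol ether formation) should give the cross-conjugated 2-silyloxydiene without touching the γ-methyls.

Step 2
Reactants: 2 triisopropyl[(4-methylpenta-1,3-dien-2-yl)oxy]silane; 3 2,2,2-trifluoroethyl acrylate
Product: 4 2,2,2-trifluoroethyl (1R)-2,2-dimethyl-4-[(triisopropylsilyl)oxy]cyclohex-3-ene-1-carboxylate
Conditions: (S)-3,3-diphenyl-1-(o-tolyl)tetrahydro-1H,3H-pyrrolo[1,2-c][1,3,2]oxazaborole·HNTf2 (15 mol%), CH2Cl2, −78 → −40 °C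
Reagents that add atoms: none
Why: Enantioselective Lewis-acid-catalysed Diels-Alder reaction in which the diene CH2 terminus (future C5) bonds to the acrylate β-carbon (C6) and the CMe2 terminus (C8) to the α-carbon (C7), an orientation favoured by both the 2-silyloxy group and the terminal methyls; C7 is set by the chiral oxazaborolidinium, which binds the s-trans acrylate and screens one face, and the adduct keeps a regiodefined enol silane between C9 and C1.

Step 3
Reactants: 4 2,2,2-trifluoroethyl (1R)-2,2-dimethyl-4-[(triisopropylsilyl)oxy]cyclohex-3-ene-1-carboxylate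
Product: 5 {(1R)-2,2-dimethyl-4-[(triisopropylsilyl)oxy]cyclohex-3-en-1-yl}methanol
Conditions: LiAlH4, Et2O, 0 °C
Reagents that add atoms: none
Why: Hydride reduction of the activated ester to the primary alcohol; the triisopropylsilyl enol ether is inert to LiAlH4 and C7 is not touched.

Step 4
Reactants: 5 {(1R)-2,2-dimethyl-4-[(triisopropylsilyl)oxy]cyclohex-3-en-1-yl}methanol
Product: 6 {(1R)-2,2-dimethyl-4-[(triisopropylsilyl)oxy]cyclohex-3-en-1-yl}methyl 4-methylbenzenesulfonate
Conditions: TsCl, Et3N, DMAP (cat.), CH2Cl2, 0 °C → rt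
Reagents that add atoms: 4-toluenesulfonyl chloride, Cc1ccc(cc1)S(=O)(=O)Cl
Why: Sulfonylation of the primary alcohol under amine base, conditions that leave the hindered silyl enol ether alone.

Step 5
Reactants: 6 {(1R)-2,2-dimethyl-4-[(triisopropylsilyl)oxy]cyclohex-3-en-1-yl}methyl 4-methylbenzenesulfonate
Product: 7 triisopropyl{[(4S)-3,3-dimethyl-4-(3-methylbut-2-en-1-yl)cyclohex-1-en-1-yl]oxy}silane
Conditions: Me2C=CHMgBr, CuI (10 mol%), THF, 0 °C → rt
Reagents that add atoms: (2-methylprop-1-en-1-yl)magnesium bromide, CC(C)=C[Mg]Br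
Why: Copper-catalysed sp3-sp2 cross-coupling of an alkenyl Grignard reagent with the primary tosylate turns the former ester carbon into the CH2 of the C7 prenyl group; the substitution does not involve the stereocentre.

Step 6
Reactants: 7 triisopropyl{[(4S)-3,3-dimethyl-4-(3-methylbut-2-en-1-yl)cyclohex-1-en-1-yl]oxy}silane
Product: 10 (4S)-3,3-dimethyl-2-methylidene-4-(3-methylbut-2-en-1-yl)cyclohexan-1-one, via Mannich base 8 (not isolated), via trimethylammonium iodide 9 (not isolated)
Conditions: CH2=NMe2+ I−, CH2Cl2, rt; then MeI; then DBU, CH2Cl2, rt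
Reagents that add atoms: N,N-dimethylmethyleneiminium iodide, C=[N+](C)C.[I-]; iodomethane, CI (its methyl stays in 9 and leaves with the amine)
Why: Mannich reaction of the silyl enol ether places one carbon on C1 only, because the enol silane position was fixed by the cycloaddition, and N-methylation followed by E1cB (Hofmann-type) elimination gives the C1-methylene ketone, which cannot tautomerise into the ring because C8 is quaternary.

Step 7
Reactants: 10 (4S)-3,3-dimethyl-2-methylidene-4-(3-methylbut-2-en-1-yl)cyclohexan-1-one; 11 3-(trimethylsilyl)prop-2-ynal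
Product: 14 (2R,4S)-3,3-dimethyl-2,4-bis(3-methylbut-2-en-1-yl)-2-[3-(trimethylsilyl)-1-(trimethylsilyloxy)prop-2-yn-1-yl]cyclohexan-1-one (carbinol epimers), via lithium enolate 12 (not isolated), via lithium aldolate 13 (not isolated)
Conditions: (Me2C=CH)2CuLi, Et2O/THF, −78 °C; then 11, −78 °C; then TMSCl, Et3N, −78 → 0 °C
Reagents that add atoms: lithium bis(2-methylprop-1-en-1-yl)cuprate, [Li+].CC(C)=C[Cu-]C=C(C)C; chlorotrimethylsilane, C[Si](C)(C)Cl
Why: Conjugate addition of the alkenyl cuprate to the exocyclic enone completes the C1 prenyl group and gives the C1=C9 enolate regiospecifically, and its aldol addition to the unhindered ynal should occur axially, anti to the pseudoaxial C8 methyl of the half-chair that keeps the C7 prenyl equatorial, that is trans to the C7 prenyl, which sets quaternary C1 with its prenyl cis to the C7 prenyl; silylation in the flask blocks retro-aldol cleavage and the carbinol epimers are cleared in step 15.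

Step 8
Reactants: 15 3-methylbut-2-en-1-yl acetate (prenyl acetate)
Product: 16 (2E)-3-methyl-4-oxobut-2-en-1-yl acetate
Conditions: SeO2, 1,4-dioxane, 80 °C
Reagents that add atoms: selenium dioxide, O=[Se]=O
Why: Riley allylic oxidation (ene reaction, then [2,3]-shift) attacks the methyl trans to the acetoxymethyl group and should give the (E)-enal.

Step 9
Reactants: 16 (2E)-3-methyl-4-oxobut-2-en-1-yl acetate
Product: 17 (2E,4S)-4-hydroxy-3-methylhepta-2,6-dien-1-yl acetate
Conditions: (−)-Ipc2B(allyl), Et2O, −78 °C; then 30% H2O2, aq NaHCO3, 0 °C → rt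
Reagents that add atoms: (−)-B-allyldiisopinocampheylborane, C=CCB([C@@H]1C[C@@H]2C[C@H]([C@H]1C)C2(C)C)[C@@H]1C[C@@H]2C[C@H]([C@H]1C)C2(C)C
Why: Asymmetric allylboration through a closed chair transition state adds 1,2 to the enal, the isopinocampheyl groups selecting the aldehyde face that gives the (4S) carbinol; the acetate is untouched at −78 °C and under the buffered oxidative work-up.

Step 10
Reactants: 17 (2E,4S)-4-hydroxy-3-methylhepta-2,6-dien-1-yl acetate
Product: 18 (2E,4S)-4-[(tert-butyldimethylsilyl)oxy]-3-methylhepta-2,6-dien-1-yl acetate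
Conditions: TBSCl, imidazole, DMF, rt
Reagents that add atoms: tert-butyldimethylsilyl chloride, CC(C)(C)[Si](C)(C)Cl
Why: Standard silylation of the secondary allylic alcohol; the silyl ether later survives amide bases, gold catalysis and methoxide.

Step 11
Reactants: 18 (2E,4S)-4-[(tert-butyldimethylsilyl)oxy]-3-methylhepta-2,6-dien-1-yl acetate
Product: 19 (2E,4S)-4-[(tert-butyldimethylsilyl)oxy]-3,7-dimethylocta-2,6-dien-1-yl acetate
Conditions: second-generation Grubbs catalyst RuCl2(=CHPh)(PCy3)(H2IMes) (3 mol%), 2-methylbut-2-ene/CH2Cl2, 40 °C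
Reagents that add atoms: 2-methylbut-2-ene, CC=C(C)C
Why: Olefin cross-metathesis of the terminal alkene with excess 2-methylbut-2-ene gives the prenyl terminus, while the trisubstituted allylic olefin is too hindered to react.

Step 12
Reactants: 19 (2E,4S)-4-[(tert-butyldimethylsilyl)oxy]-3,7-dimethylocta-2,6-dien-1-yl acetate
Product: 20 (2E,4S)-4-[(tert-butyldimethylsilyl)oxy]-3,7-dimethylocta-2,6-dien-1-ol
Conditions: K2CO3 (cat.), MeOH, 0 °C
Reagents that add atoms: none
Why: Base-catalysed methanolysis (transesterification) removes the acetate and leaves the silyl ether in place.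

Step 13
Reactants: 20 (2E,4S)-4-[(tert-butyldimethylsilyl)oxy]-3,7-dimethylocta-2,6-dien-1-ol
Product: 21 {[(2E,4S)-1-bromo-3,7-dimethylocta-2,6-dien-4-yl]oxy}(tert-butyl)dimethylsilane
Conditions: CBr4, PPh3, CH2Cl2, 0 °C
Reagents that add atoms: carbon tetrabromide, BrC(Br)(Br)Br
Why: The Appel reaction converts the primary allylic alcohol into the bromide by SN2 displacement without allylic transposition or loss of olefin geometry.

Step 14
Reactants: 14 (2R,4S)-3,3-dimethyl-2,4-bis(3-methylbut-2-en-1-yl)-2-[3-(trimethylsilyl)-1-(trimethylsilyloxy)prop-2-yn-1-yl]cyclohexan-1-one; 21 {[(2E,4S)-1-bromo-3,7-dimethylocta-2,6-dien-4-yl]oxy}(tert-butyl)dimethylsilane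
Product: 23 ring C β-hydroxy ketone: C9 ketone, C5 (epimers) carrying the (2E,4S)-4-(tert-butyldimethylsilyloxy)-3,7-dimethylocta-2,6-dienyl chain, C1 (R) carrying prenyl and 1-hydroxy-3-(trimethylsilyl)prop-2-ynyl (epimers), C7 (R) prenyl, via C5-alkylated trimethylsilyl ether 22 (not isolated)
Conditions: LDA, THF, −78 °C; then 21, DMPU, −78 → −30 °C; then 10% aq citric acid, MeOH, rt
Reagents that add atoms: none
Why: With C1 quaternary the ketone has one enolisable position, so kinetic deprotonation and SN2 alkylation with the primary allylic bromide (enolate alkylation) place the chain on C5 with the E-olefin and the (S) silyl ether intact, and the mild acid removes only the O-trimethylsilyl group; the C5 configuration does not matter because C5 becomes sp2 in step 17.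

Step 15
Reactants: 23 ring C β-hydroxy ketone
Product: 24 ring C diketone: as 23 but with a 3-(trimethylsilyl)prop-2-ynoyl group on C1 (1S, 7R; C5 epimers)
Conditions: Dess-Martin periodinane, NaHCO3, CH2Cl2, 0 °C → rt
Reagents that add atoms: none
Why: Dess-Martin oxidation of the propargylic alcohol gives the non-enolisable 1,3-diketone under buffered conditions that avoid retro-Claisen cleavage and removes the carbinol stereocentre.

Step 16
Reactants: 24 ring C diketone with 3-(trimethylsilyl)prop-2-ynoyl on C1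
Product: 25 ring C diketone with 3-bromoprop-2-ynoyl on C1 (1S, 7R; C5 epimers)
Conditions: NBS, AgNO3 (20 mol%), acetone, 0 °C, dark
Reagents that add atoms: N-bromosuccinimide, O=C1CCC(=O)N1Br
Why: Silver-mediated desilylative bromination of the alkynylsilane (silver acetylide, then electrophilic bromine) gives the 1-bromoalkyne, and a short reaction at 0 °C in the dark is meant to spare the trisubstituted olefins.

Step 17
Reactants: 25 ring C diketone with 3-bromoprop-2-ynoyl on C1
Product: 26 ring C enol silane: C9 O-tert-butyldimethylsilyl enol ether (C5=C9) with the (2E,4S)-4-(tert-butyldimethylsilyloxy)-3,7-dimethylocta-2,6-dienyl chain on C5, prenyl and 3-bromoprop-2-ynoyl on C1 (1S), gem-dimethyl on C8 and prenyl on C7 (7R), the two ring prenyls cis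
Conditions: TBSOTf, i-Pr2NEt, CH2Cl2, −78 → 0 °C
Reagents that add atoms: tert-butyldimethylsilyl triflate, CC(C)(C)[Si](C)(C)OS(=O)(=O)C(F)(F)F
Why: Soft enolisation with a silyl triflate and a hindered amine gives the only possible enol silane, C5=C9, both C5 epimers converging, and the non-nucleophilic base avoids conjugate addition to the bromoynone.

Step 18
Reactants: 26 ring C enol silane with bromoynone on C1
Product: 27 (1R,5R,7R)-4-bromo-5-[(2E,4S)-4-(tert-butyldimethylsilyloxy)-3,7-dimethylocta-2,6-dien-1-yl]-8,8-dimethyl-1,7-bis(3-methylbut-2-en-1-yl)bicyclo[3.3.1]non-3-ene-2,9-dione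
Conditions: [Au(NCMe)(P(t-Bu)2(2-biphenylyl))]SbF6 (5 mol%, monovalent gold), acetone (reagent grade), rt
Reagents that add atoms: none
Why: The cationic gold complex binds the C3-C4 triple bond and the C5 terminus of the C5=C9 enol silane adds anti to gold at C4, the β-carbon of the ynone; the C3 vinyl-gold species is protodeaurated and the silyloxocarbenium ion loses silicon to water, leaving the C9 ketone. The closest known reaction type is the gold-catalysed carbocyclisation of cyclic silyl enol ethers onto tethered alkynes and 1-haloalkynes, which gives bicyclo[3.3.1]nonenones. Ring B (C1-C2-C3-C4-C5-C9) closes in the 6-endo-dig mode, both alkyne carbons ending inside the ring. The new stereocentre C5 is controlled by C1: the three-atom acyl arm can reach C5 only on its own face, so the bridge forms cis-1,3-diaxial and the side chain is pushed to the other face, while the C7 prenyl, trans to the arm, stays equatorial (exo). The step needs 6-endo over 5-exo closure and attack by the enol silane and not by the C1 prenyl olefin; ynone polarisation places the electrophilic site at C4, the 5-exo product would be a strained bicyclo[2.2.1] alkylidene, and the enol silane is far more nucleophilic than a trisubstituted alkene. Because C1 is quaternary the enol silane is regiodefined, and the bromine retained on C4 allows the later exchange for oxygen.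

Step 19
Reactants: 27 C4-bromo bicyclic enedione
Product: 28 (1R,5S,7R)-5-[(2E,4S)-4-(tert-butyldimethylsilyloxy)-3,7-dimethylocta-2,6-dien-1-yl]-4-methoxy-8,8-dimethyl-1,7-bis(3-methylbut-2-en-1-yl)bicyclo[3.3.1]non-3-ene-2,9-dione
Conditions: NaOMe, MeOH/THF, 0 °C
Reagents that add atoms: sodium methoxide, C[O-].[Na+]
Why: Addition-elimination (vinylogous acyl substitution) of methoxide at C4 of the β-bromoenone gives the vinylogous ester; both bridgeheads are quaternary, so nothing can epimerise, and the low temperature limits retro-Claisen attack at C9.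

Step 20
Reactants: 29 3,4-dihydroxybenzoic acid
Product: 30 tert-butyldimethylsilyl 3,4-bis[(tert-butyldimethylsilyl)oxy]benzoate
Conditions: TBSCl (3.5 equiv), imidazole, DMF, rt
Reagents that add atoms: tert-butyldimethylsilyl chloride, CC(C)(C)[Si](C)(C)Cl
Why: Exhaustive silylation protects both phenols and converts the acid into a silyl ester that serves as the acid chloride precursor.

Step 21
Reactants: 30 tert-butyldimethylsilyl 3,4-bis[(tert-butyldimethylsilyl)oxy]benzoate
Product: 31 3,4-bis[(tert-butyldimethylsilyl)oxy]benzoyl chloride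
Conditions: (COCl)2, DMF (cat.), CH2Cl2, 0 °C → rt
Reagents that add atoms: oxalyl chloride, ClC(=O)C(=O)Cl
Why: Silyl esters are converted directly into acid chlorides by oxalyl chloride and catalytic DMF (Vilsmeier-type activation) under neutral conditions that keep the aryl silyl ethers.

Step 22
Reactants: 28 C4-methoxy bicyclic enedione; 31 3,4-bis[(tert-butyldimethylsilyl)oxy]benzoyl chloride
Product: 32 (1S,5S,7R)-3-{3,4-bis[(tert-butyldimethylsilyl)oxy]benzoyl}-5-[(2E,4S)-4-(tert-butyldimethylsilyloxy)-3,7-dimethylocta-2,6-dien-1-yl]-4-methoxy-8,8-dimethyl-1,7-bis(3-methylbut-2-en-1-yl)bicyclo[3.3.1]non-3-ene-2,9-dione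
Conditions: LiTMP, THF, −78 °C; then 31, −78 → −40 °C
Reagents that add atoms: none
Why: Directed deprotonation of the C3 vinylic hydrogen (α to the C2 carbonyl, next to the C4 methoxy group, and the only acidic C-H because both bridgeheads are quaternary) followed by C-acylation of the vinyllithium with the acid chloride installs the aroyl group.

Step 23
Reactants: 32 tris-silylated C3-aroyl methyl enol ether
Product: 33 (1S,5S,7R)-3-(3,4-dihydroxybenzoyl)-5-[(2E,4S)-4-hydroxy-3,7-dimethylocta-2,6-dien-1-yl]-4-methoxy-8,8-dimethyl-1,7-bis(3-methylbut-2-en-1-yl)bicyclo[3.3.1]non-3-ene-2,9-dione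
Conditions: TBAF, AcOH, THF, 0 °C → rt (degassed)
Reagents that add atoms: none
Why: Fluoride-mediated desilylation removes the two aryl silyl ethers and the allylic silyl ether, and buffering with acetic acid protects the catechol and the vinylogous ester from base.

Step 24
Reactants: 33 C4-methoxy triol
Product: 34 (1S,5S,7R)-3-(3,4-dihydroxybenzoyl)-4-hydroxy-5-[(2E,4S)-4-hydroxy-3,7-dimethylocta-2,6-dien-1-yl]-8,8-dimethyl-1,7-bis(3-methylbut-2-en-1-yl)bicyclo[3.3.1]non-3-ene-2,9-dione (target, CNP0142498.1)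
Conditions: LiCl, DMSO, 120 °C, argon; then dilute aq HCl work-up
Reagents that add atoms: none
Why: SN2 demethylation of the vinylogous methyl ester by chloride (Krapcho-type) releases the enolised β-triketone without the strong acid or base that would cyclise the enol onto a prenyl group or oxidise the catechol.

**Compound list**

1 | mesityl oxide (4-methylpent-3-en-2-one) | CC(=O)C=C(C)C | starting material
2 | triisopropyl[(4-methylpenta-1,3-dien-2-yl)oxy]silane | C=C(O[Si](C(C)C)(C(C)C)C(C)C)C=C(C)C | intermediate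
3 | 2,2,2-trifluoroethyl acrylate | C=CC(=O)OCC(F)(F)F | starting material
4 | 2,2,2-trifluoroethyl (1R)-2,2-dimethyl-4-[(triisopropylsilyl)oxy]cyclohex-3-ene-1-carboxylate | O=C(OCC(F)(F)F)[C@@H]1CCC(O[Si](C(C)C)(C(C)C)C(C)C)=CC1(C)C | intermediate
5 | {(1R)-2,2-dimethyl-4-[(triisopropylsilyl)oxy]cyclohex-3-en-1-yl}methanol | OC[C@@H]1CCC(O[Si](C(C)C)(C(C)C)C(C)C)=CC1(C)C | intermediate
6 | {(1R)-2,2-dimethyl-4-[(triisopropylsilyl)oxy]cyclohex-3-en-1-yl}methyl 4-methylbenzenesulfonate | Cc1ccc(cc1)S(=O)(=O)OC[C@@H]1CCC(O[Si](C(C)C)(C(C)C)C(C)C)=CC1(C)C | intermediate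
7 | triisopropyl{[(4S)-3,3-dimethyl-4-(3-methylbut-2-en-1-yl)cyclohex-1-en-1-yl]oxy}silane | CC(C)=CC[C@@H]1CCC(O[Si](C(C)C)(C(C)C)C(C)C)=CC1(C)C | intermediate
8 | (4S)-2-[(dimethylamino)methyl]-3,3-dimethyl-4-(3-methylbut-2-en-1-yl)cyclohexan-1-one (C2 epimers; Mannich base) | CC(C)=CC[C@@H]1CCC(=O)C(CN(C)C)C1(C)C | intermediate
9 | trimethylammonium iodide of 8 | CC(C)=CC[C@@H]1CCC(=O)C(C[N+](C)(C)C)C1(C)C.[I-] | intermediate
10 | (4S)-3,3-dimethyl-2-methylidene-4-(3-methylbut-2-en-1-yl)cyclohexan-1-one | CC(C)=CC[C@@H]1CCC(=O)C(=C)C1(C)C | intermediate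
11 | 3-(trimethylsilyl)prop-2-ynal | C[Si](C)(C)C#CC=O | starting material
12 | lithium (4S)-3,3-dimethyl-2,4-bis(3-methylbut-2-en-1-yl)cyclohex-1-en-1-olate | CC(C)=CC[C@@H]1CCC([O-])=C(CC=C(C)C)C1(C)C.[Li+] | intermediate
13 | lithium alkoxide of the C1 aldol adduct (2R,4S; carbinol epimers) | CC(C)=CC[C@@H]1CCC(=O)[C@@](CC=C(C)C)(C([O-])C#C[Si](C)(C)C)C1(C)C.[Li+] | intermediate
14 | (2R,4S)-3,3-dimethyl-2,4-bis(3-methylbut-2-en-1-yl)-2-[3-(trimethylsilyl)-1-(trimethylsilyloxy)prop-2-yn-1-yl]cyclohexan-1-one (carbinol epimers) | CC(C)=CC[C@@H]1CCC(=O)[C@@](CC=C(C)C)(C(O[Si](C)(C)C)C#C[Si](C)(C)C)C1(C)C | intermediate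
15 | 3-methylbut-2-en-1-yl acetate (prenyl acetate) | CC(C)=CCOC(C)=O | starting material
16 | (2E)-3-methyl-4-oxobut-2-en-1-yl acetate | CC(=O)OC/C=C(\C)C=O | intermediate
17 | (2E,4S)-4-hydroxy-3-methylhepta-2,6-dien-1-yl acetate | CC(=O)OC/C=C(\C)[C@@H](O)CC=C | intermediate
18 | (2E,4S)-4-[(tert-butyldimethylsilyl)oxy]-3-methylhepta-2,6-dien-1-yl acetate | CC(=O)OC/C=C(\C)[C@@H](O[Si](C)(C)C(C)(C)C)CC=C | intermediate
19 | (2E,4S)-4-[(tert-butyldimethylsilyl)oxy]-3,7-dimethylocta-2,6-dien-1-yl acetate | CC(=O)OC/C=C(\C)[C@@H](O[Si](C)(C)C(C)(C)C)CC=C(C)C | intermediate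
20 | (2E,4S)-4-[(tert-butyldimethylsilyl)oxy]-3,7-dimethylocta-2,6-dien-1-ol | OC/C=C(\C)[C@@H](O[Si](C)(C)C(C)(C)C)CC=C(C)C | intermediate
21 | {[(2E,4S)-1-bromo-3,7-dimethylocta-2,6-dien-4-yl]oxy}(tert-butyl)dimethylsilane | BrC/C=C(\C)[C@@H](O[Si](C)(C)C(C)(C)C)CC=C(C)C | intermediate
22 | C5-alkylated trimethylsilyl ether (1R,7R; C5 and carbinol epimers) | CC(C)=CC[C@@H]1CC(C/C=C(\C)[C@@H](O[Si](C)(C)C(C)(C)C)CC=C(C)C)C(=O)[C@@](CC=C(C)C)(C(O[Si](C)(C)C)C#C[Si](C)(C)C)C1(C)C | intermediate
23 | ring C β-hydroxy ketone with C5 chain and 1-hydroxy-3-(trimethylsilyl)prop-2-ynyl on C1 (1R,7R; C5 and carbinol epimers) | CC(C)=CC[C@@H]1CC(C/C=C(\C)[C@@H](O[Si](C)(C)C(C)(C)C)CC=C(C)C)C(=O)[C@@](CC=C(C)C)(C(O)C#C[Si](C)(C)C)C1(C)C | intermediate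
24 | ring C diketone with 3-(trimethylsilyl)prop-2-ynoyl on C1 (1S,7R; C5 epimers) | CC(C)=CC[C@@H]1CC(C/C=C(\C)[C@@H](O[Si](C)(C)C(C)(C)C)CC=C(C)C)C(=O)[C@@](CC=C(C)C)(C(=O)C#C[Si](C)(C)C)C1(C)C | intermediate
25 | ring C diketone with 3-bromoprop-2-ynoyl on C1 (1S,7R; C5 epimers) | CC(C)=CC[C@@H]1CC(C/C=C(\C)[C@@H](O[Si](C)(C)C(C)(C)C)CC=C(C)C)C(=O)[C@@](CC=C(C)C)(C(=O)C#CBr)C1(C)C | intermediate
26 | ring C C5=C9 tert-butyldimethylsilyl enol ether with the chain on C5, prenyl and 3-bromoprop-2-ynoyl on C1 (1S,7R) | CC(C)=CC[C@@H]1CC(C/C=C(\C)[C@@H](O[Si](C)(C)C(C)(C)C)CC=C(C)C)=C(O[Si](C)(C)C(C)(C)C)[C@@](CC=C(C)C)(C(=O)C#CBr)C1(C)C | intermediate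
27 | (1R,5R,7R)-4-bromo-5-[(2E,4S)-4-(tert-butyldimethylsilyloxy)-3,7-dimethylocta-2,6-dien-1-yl]-8,8-dimethyl-1,7-bis(3-methylbut-2-en-1-yl)bicyclo[3.3.1]non-3-ene-2,9-dione | CC(C)=CC[C@@H]1C[C@]2(C/C=C(\C)[C@@H](O[Si](C)(C)C(C)(C)C)CC=C(C)C)C(=O)[C@@](CC=C(C)C)(C(=O)C=C2Br)C1(C)C | intermediate
28 | (1R,5S,7R)-4-methoxy analogue of 27 | CC(C)=CC[C@@H]1C[C@]2(C/C=C(\C)[C@@H](O[Si](C)(C)C(C)(C)C)CC=C(C)C)C(=O)[C@@](CC=C(C)C)(C(=O)C=C2OC)C1(C)C | intermediate
29 | 3,4-dihydroxybenzoic acid | OC(=O)c1ccc(O)c(O)c1 | starting material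
30 | tert-butyldimethylsilyl 3,4-bis[(tert-butyldimethylsilyl)oxy]benzoate | CC(C)(C)[Si](C)(C)OC(=O)c1ccc(O[Si](C)(C)C(C)(C)C)c(O[Si](C)(C)C(C)(C)C)c1 | intermediate
31 | 3,4-bis[(tert-butyldimethylsilyl)oxy]benzoyl chloride | ClC(=O)c1ccc(O[Si](C)(C)C(C)(C)C)c(O[Si](C)(C)C(C)(C)C)c1 | intermediate
32 | (1S,5S,7R)-3-{3,4-bis[(tert-butyldimethylsilyl)oxy]benzoyl}-4-methoxy compound with silylated chain | CC(C)=CC[C@@H]1C[C@]2(C/C=C(\C)[C@@H](O[Si](C)(C)C(C)(C)C)CC=C(C)C)C(=O)[C@@](CC=C(C)C)(C(=O)C(C(=O)c3ccc(O[Si](C)(C)C(C)(C)C)c(O[Si](C)(C)C(C)(C)C)c3)=C2OC)C1(C)C | intermediate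
33 | (1S,5S,7R)-3-(3,4-dihydroxybenzoyl)-5-[(2E,4S)-4-hydroxy-3,7-dimethylocta-2,6-dien-1-yl]-4-methoxy-8,8-dimethyl-1,7-bis(3-methylbut-2-en-1-yl)bicyclo[3.3.1]non-3-ene-2,9-dione | CC(C)=CC[C@@H]1C[C@]2(C/C=C(\C)[C@@H](O)CC=C(C)C)C(=O)[C@@](CC=C(C)C)(C(=O)C(C(=O)c3ccc(O)c(O)c3)=C2OC)C1(C)C | intermediate
34 | CNP0142498.1, (1S,5S,7R)-3-(3,4-dihydroxybenzoyl)-4-hydroxy-5-[(2E,4S)-4-hydroxy-3,7-dimethylocta-2,6-dien-1-yl]-8,8-dimethyl-1,7-bis(3-methylbut-2-en-1-yl)bicyclo[3.3.1]non-3-ene-2,9-dione | CC(C)=CC[C@@H]1C[C@]2(C/C=C(\C)[C@@H](O)CC=C(C)C)C(=O)[C@@](CC=C(C)C)(C(=O)C(C(=O)c3ccc(O)c(O)c3)=C2O)C1(C)C | target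

**Step count**

Total step count: 24. Longest linear sequence: 16 steps (steps 1-7, 14-19 and 22-24).

**Steps most likely to fail**

Step 18 (key step). The cyclisation may be diverted by attack of the C1 prenyl olefin on the gold-activated alkyne (1,6-enyne cyclisation), by 1,2-migration of bromine through a gold vinylidene, or by loss of the enol silane to the ketone before the C-C bond forms. The fallback builds ring B by an Effenberger annulation and sets out from enone 10. Addition of (Me2C=CH)2CuLi to 10 with a protic quench would give (4S)-3,3-dimethyl-2,4-bis(3-methylbut-2-en-1-yl)cyclohexan-1-one F1. Kinetic enolisation (LDA, TBSCl, THF/HMPA, −78 °C) would give the C5=C9 enol silane tert-butyl{[(4R)-5,5-dimethyl-4,6-bis(3-methylbut-2-en-1-yl)cyclohex-1-en-1-yl]oxy}dimethylsilane F2. Treatment with malonyl dichloride (Et2O, −20 °C → rt, then KOH, BnEt3NCl, H2O) should acylate C5 and then C1, the second bond again forming trans to the C7 prenyl, to give the C5-H bicyclic trione 4-hydroxy-8,8-dimethyl-1,7-bis(3-methylbut-2-en-1-yl)bicyclo[3.3.1]non-3-ene-2,9-dione F3. O-Methylation (Me2SO4, K2CO3, acetone) and separation from the C2-methoxy regioisomer would give the 4-methoxy compound F4. Bridgehead deprotonation at C5 (LDA, THF, −78 °C) and alkylation with bromide 21 would return to the route at 28.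

Step 7. The aldol of the hindered tetrasubstituted enolate may be slow or reversible, so that retro-aldol cleavage outruns silylation, or its facial selectivity may be eroded. The fallback separates the two events and sets out from 10. Cuprate addition in the presence of TMSCl would give the isolable enol silane trimethyl{[(4S)-3,3-dimethyl-2,4-bis(3-methylbut-2-en-1-yl)cyclohex-1-en-1-yl]oxy}silane F5. A Mukaiyama aldol addition with 11 (BF3·OEt2, CH2Cl2, −78 °C), in which the aldehyde is activated and no basic aldolate is formed, would give the free aldol (2R,4S)-2-[1-hydroxy-3-(trimethylsilyl)prop-2-yn-1-yl]-3,3-dimethyl-2,4-bis(3-methylbut-2-en-1-yl)cyclohexan-1-one F6. Silylation (TMSCl, imidazole, CH2Cl2) would return to the route at 14.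

Step 2. The cis-methyl on the diene terminus slows the cycloaddition, so conjugate addition without ring closure, hydrolysis of the diene by the acidic catalyst, or poor facial discrimination may take over. The fallback replaces catalyst control by auxiliary control and sets out from diene 2. Cycloaddition with (S)-3-acryloyl-4-benzyloxazolidin-2-one (Et2AlCl, CH2Cl2, −78 °C) proceeds through the chelated s-cis imide, and the diene adds anti to the benzyl group. It should give (4S)-4-benzyl-3-{(1R)-2,2-dimethyl-4-[(triisopropylsilyl)oxy]cyclohex-3-ene-1-carbonyl}oxazolidin-2-one F7. Reductive removal of the auxiliary (LiBH4, THF/MeOH, 0 °C) would return to the route at alcohol 5.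

**Further compounds**

F1 | step 18 | (4S)-3,3-dimethyl-2,4-bis(3-methylbut-2-en-1-yl)cyclohexan-1-one (C2 epimers) | CC(C)=CC[C@@H]1CCC(=O)C(CC=C(C)C)C1(C)C
F2 | step 18 | tert-butyl{[(4R)-5,5-dimethyl-4,6-bis(3-methylbut-2-en-1-yl)cyclohex-1-en-1-yl]oxy}dimethylsilane (C6 epimers) | CC(C)=CC[C@@H]1CC=C(O[Si](C)(C)C(C)(C)C)C(CC=C(C)C)C1(C)C
F3 | step 18 | 4-hydroxy-8,8-dimethyl-1,7-bis(3-methylbut-2-en-1-yl)bicyclo[3.3.1]non-3-ene-2,9-dione (C1 and C7 as in 28, C5-H) | CC(C)=CC[C@@H]1C[C@@H]2C(=O)[C@@](CC=C(C)C)(C(=O)C=C2O)C1(C)C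
F4 | step 18 | 4-methoxy-8,8-dimethyl-1,7-bis(3-methylbut-2-en-1-yl)bicyclo[3.3.1]non-3-ene-2,9-dione (C1 and C7 as in 28, C5-H) | CC(C)=CC[C@@H]1C[C@@H]2C(=O)[C@@](CC=C(C)C)(C(=O)C=C2OC)C1(C)C
F5 | step 7 | trimethyl{[(4S)-3,3-dimethyl-2,4-bis(3-methylbut-2-en-1-yl)cyclohex-1-en-1-yl]oxy}silane | CC(C)=CC[C@@H]1CCC(O[Si](C)(C)C)=C(CC=C(C)C)C1(C)C
F6 | step 7 | (2R,4S)-2-[1-hydroxy-3-(trimethylsilyl)prop-2-yn-1-yl]-3,3-dimethyl-2,4-bis(3-methylbut-2-en-1-yl)cyclohexan-1-one (carbinol epimers) | CC(C)=CC[C@@H]1CCC(=O)[C@@](CC=C(C)C)(C(O)C#C[Si](C)(C)C)C1(C)C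
F7 | step 2 | (4S)-4-benzyl-3-{(1R)-2,2-dimethyl-4-[(triisopropylsilyl)oxy]cyclohex-3-ene-1-carbonyl}oxazolidin-2-one | O=C([C@@H]1CCC(O[Si](C(C)C)(C(C)C)C(C)C)=CC1(C)C)N1[C@@H](Cc2ccccc2)COC1=O
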